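**Plan**

- Retrosynthesis: the four O–benzyl bonds are cut first (C6/C6' phenols, C2/C2' hemiketal hydroxyls), then the two C2–CH3 bonds, then the two O1–C2 acetal bonds and the two C3–C3a aryl–acyl bonds. This leaves a 6,6'-dibenzyloxy-4,4',5,5'-tetramethoxybiphenyl-2,2'-diol that maps onto ellagic acid; the C7–C7' biaryl bond is never cut.
- Forward: ellagic acid supplies the biaryl and the oxygen pattern. Its lactones are opened, each carboxyl carbon is exchanged for OH (reduction, Swern, Baeyer–Villiger), a glyoxal acetal is attached at each future C3a by ortho-lithiation, and both furanone rings close by acetal formation in step 8. No ring forms after that.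
- Enabling feature: in each benzofuran-3(2H)-one ring (O1, C2, C3, C3a, C7a) C2 lies between the ring oxygen O1 and the C3 ketone and carries the methyl group. As a 2-benzyloxy acetal its C2–H can be removed to give a flat, aromatic 3-oxidobenzofuran, and C-methylation gives a mixed ketal with neither C2–H nor C2–OH.
- Stereochemistry: C2 and C2' are both set in step 9 by a chiral quaternary ammonium counter-ion (catalyst control at two independent sites) and are carried unchanged through the final neutral hydrogenolysis.

Key step: step 9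

Assumption: the given structure defines only C2 and C2'; the biaryl axis flanked by four oxygen substituents has no descriptor and is left uncontrolled, so the ellagic-derived intermediates are racemic about it and, if rotation is slow, 21 and 22 would be atropisomer pairs sharing the (2R,2'R) centers.

**Route**

Step 1
Reactants: 1 ellagic acid; 2 iodomethane
Product: 3 3,3',4,4'-tetra-O-methylellagic acid
Conditions: MeI, K2CO3, DMF, 60 °C
Reagents that add atoms: iodomethane, CI
Why: Williamson etherification: the four phenols are by far the most acidic sites of 1 and are methylated by MeI under carbonate, while the two biaryl lactones stay closed under anhydrous conditions.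

Step 2
Reactants: 3 3,3',4,4'-tetra-O-methylellagic acid; 4 benzyl bromide
Product: 6 dibenzyl 6,6'-bis(benzyloxy)-4,4',5,5'-tetramethoxybiphenyl-2,2'-dicarboxylate, via tetrapotassium diphenolate dicarboxylate 5 (not isolated)
Conditions: KOH, H2O–DMSO, 80 °C; then BnBr, Bu4NI (cat.), rt
Reagents that add atoms: potassium hydroxide, [K+].[OH-]; benzyl bromide, BrCc1ccccc1
Why: Saponification of both six-membered aryl lactones followed by exhaustive Williamson and carboxylate O-benzylation, the classical way from ellagic acid ethers to hexa-O-alkyl diphenates; the phenolates are alkylated before the carboxylates, so a phenolate never faces a benzyl ester and relactonisation is avoided.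

Step 3
Reactants: 6 dibenzyl 6,6'-bis(benzyloxy)-4,4',5,5'-tetramethoxybiphenyl-2,2'-dicarboxylate
Product: 7 [6,6'-bis(benzyloxy)-4,4',5,5'-tetramethoxybiphenyl-2,2'-diyl]dimethanol
Conditions: LiAlH4, THF, 0 °C to rt; aq. NaOH work-up
Reagents that add atoms: none
Why: LiAlH4 reduction of the two benzyl esters to primary alcohols; aryl methyl and aryl benzyl ethers are inert to hydride.

Step 4
Reactants: 7 [6,6'-bis(benzyloxy)-4,4',5,5'-tetramethoxybiphenyl-2,2'-diyl]dimethanol
Product: 8 6,6'-bis(benzyloxy)-4,4',5,5'-tetramethoxybiphenyl-2,2'-dicarbaldehyde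
Conditions: (COCl)2, DMSO, CH2Cl2, -78 °C; then Et3N, -78 °C to rt
Reagents that add atoms: none
Why: Swern oxidation: both benzylic alcohols become alkoxysulfonium ions at -78 °C before the base is added, so no aldehyde coexists with a free neighbouring CH2OH and lactol or lactone formation across the biaryl is avoided.

Step 5
Reactants: 8 6,6'-bis(benzyloxy)-4,4',5,5'-tetramethoxybiphenyl-2,2'-dicarbaldehyde; 9 3-chloroperoxybenzoic acid
Product: 11 6,6'-bis(benzyloxy)-4,4',5,5'-tetramethoxybiphenyl-2,2'-diol, via bis(aryl formate) 10 (not isolated)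
Conditions: mCPBA, CH2Cl2, 0 °C to rt; aqueous wash; then K2CO3 (cat.), MeOH, rt
Reagents that add atoms: 3-chloroperoxybenzoic acid, O=C(OO)c1cccc(Cl)c1
Why: Baeyer–Villiger (Dakin-type) oxidation: in the Criegee adduct the electron-rich aryl group, with a methoxy group para to the formyl carbon, migrates in preference to hydrogen to give the aryl formates, which mild methanolysis converts into the phenols without touching the ethers.

Step 6
Reactants: 11 6,6'-bis(benzyloxy)-4,4',5,5'-tetramethoxybiphenyl-2,2'-diol; 12 chloromethyl methyl ether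
Product: 13 6,6'-bis(benzyloxy)-4,4',5,5'-tetramethoxy-2,2'-bis(methoxymethoxy)biphenyl
Conditions: MOMCl, i-Pr2NEt, CH2Cl2, 0 °C to rt
Reagents that add atoms: chloromethyl methyl ether, COCCl
Why: Standard MOM etherification of the two phenols, which removes the acidic protons and installs a strong ortho-directing group for the next step.

Step 7
Reactants: 13 6,6'-bis(benzyloxy)-4,4',5,5'-tetramethoxy-2,2'-bis(methoxymethoxy)biphenyl; 14 ethyl diethoxyacetate
Product: 16 1,1'-[6,6'-bis(benzyloxy)-4,4',5,5'-tetramethoxy-2,2'-bis(methoxymethoxy)biphenyl-3,3'-diyl]bis(2,2-diethoxyethan-1-one), via 3,3'-dilithio biaryl 15 (not isolated)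
Conditions: n-BuLi, TMEDA, THF, -20 to 0 °C; cannulate into ethyl diethoxyacetate, THF, -78 °C; then H2O
Reagents that add atoms: ethyl diethoxyacetate, CCOC(=O)C(OCC)OCC
Why: Directed ortho-metalation: the only C–H of each core ring lies between the OMOM and OMe groups and is lithiated under their cooperative direction, and acylation of the hindered aryllithium with the α,α-dialkoxy ester stops at the ketone because the chelated tetrahedral adduct survives at -78 °C and the di-ortho-substituted ketone resists a second addition.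

Step 8
Reactants: 16 1,1'-[6,6'-bis(benzyloxy)-4,4',5,5'-tetramethoxy-2,2'-bis(methoxymethoxy)biphenyl-3,3'-diyl]bis(2,2-diethoxyethan-1-one); 17 benzyl alcohol
Product: 19 2,2',6,6'-tetrakis(benzyloxy)-4,4',5,5'-tetramethoxy-7,7'-bibenzofuran-3,3'(2H,2'H)-dione (mixture of C2 epimers), via bis(2-ethoxybenzofuranone) 18 (not isolated)
Conditions: BnOH (excess), camphorsulfonic acid (cat.), toluene, 70 °C, EtOH distilled off under slightly reduced pressure
Reagents that add atoms: benzyl alcohol, OCc1ccccc1
Why: Acid-catalysed transacetalisation: the MOM groups are transferred to BnOH, each freed phenol captures the oxocarbenium ion of the neighbouring keto acetal in a 5-exo-trig closure (O1–C2 bond, ring O1–C2–C3–C3a–C7a), and the remaining ethoxy group is exchanged for benzyloxy by mass action as ethanol is removed; C2 and C2' form as epimer mixtures, which is of no consequence.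

Step 9
Reactants: 19 2,2',6,6'-tetrakis(benzyloxy)-4,4',5,5'-tetramethoxy-7,7'-bibenzofuran-3,3'(2H,2'H)-dione; 2 iodomethane
Product: 21 (2R,2'R)-2,2',6,6'-tetrakis(benzyloxy)-4,4',5,5'-tetramethoxy-2,2'-dimethyl-7,7'-bibenzofuran-3,3'(2H,2'H)-dione, via dicesium bis(benzofuran-3-olate) 20 (not isolated)
Conditions: MeI, CsOH·H2O, O-allyl-N-(9-anthracenylmethyl)cinchonidinium bromide (20 mol %), toluene–CH2Cl2, -40 °C, argon
Reagents that add atoms: iodomethane, CI
Why: Solid CsOH removes the C2–H of each acetal at the interface, because the anion is an aromatic 3-oxidobenzofuran, and the chiral ammonium cation carries it into the organic phase as a contact ion pair that attacks iodomethane by SN2 at C2, forming the C2–CH3 and C2'–CH3 bonds. The closest known reaction type is the cinchona-ammonium phase-transfer alkylation of 2-substituted benzofuran-3(2H)-ones and the methylation of 2-aryl-1-indanones; the 2-benzyloxy member of this class is a new substrate for it. No ring is closed in this step. Each new stereocenter is controlled by the catalyst alone: the cation sits on the C3 oxygen and covers one face of the planar anion, the starting C2 configuration is erased on deprotonation, and because the two sites react independently a wrong-face event ends up mainly in the separable (2R,2'S) diastereomer; the sense of induction has to be confirmed by correlation, and the pseudoenantiomeric cinchoninium salt is used if the opposite face is delivered. The step needs facial selectivity and C- over O-methylation; the latter should be secured by the soft iodide in a non-polar medium, by the cation occupying the C3 oxygen, which is also crowded by the peri C4 methoxy group, and by the fact that C-alkylation gives a ketone–ketal with no C2–H that can neither enolise nor ring-open.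

Step 10
Reactants: 21 (2R,2'R)-2,2',6,6'-tetrakis(benzyloxy)-4,4',5,5'-tetramethoxy-2,2'-dimethyl-7,7'-bibenzofuran-3,3'(2H,2'H)-dione
Product: 22 (2R,2'R)-2,2',6,6'-tetrahydroxy-4,4',5,5'-tetramethoxy-2,2'-dimethyl-7,7'-bibenzofuran-3,3'(2H,2'H)-dione (CNP0171547.1)
Conditions: H2 (1 atm), 10% Pd/C, EtOAc, rt; filter through Celite, concentrate cold
Reagents that add atoms: none
Why: Catalytic hydrogenolysis over palladium in a neutral aprotic solvent cleaves only the four PhCH2–O bonds, freeing the C6 phenols and the C2 hemiketal hydroxyls with every C2–O bond intact, so the configuration set in step 9 should be retained because neither acid nor base is present to drive ring–chain tautomerism of the hemiketal.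

**Compound list**

1 | ellagic acid | O=C1Oc2c(O)c(O)cc3C(=O)Oc4c(O)c(O)cc1c4c23 | starting material
2 | iodomethane | CI | starting material
3 | 3,3',4,4'-tetra-O-methylellagic acid | O=C1Oc2c(OC)c(OC)cc3C(=O)Oc4c(OC)c(OC)cc1c4c23 | intermediate
4 | benzyl bromide | BrCc1ccccc1 | starting material
5 | tetrapotassium 4,4',5,5'-tetramethoxy-6,6'-dioxidobiphenyl-2,2'-dicarboxylate | COc1cc(C(=O)[O-])c(-c2c(C(=O)[O-])cc(OC)c(OC)c2[O-])c([O-])c1OC.[K+].[K+].[K+].[K+] | intermediate
6 | dibenzyl 6,6'-bis(benzyloxy)-4,4',5,5'-tetramethoxybiphenyl-2,2'-dicarboxylate | COc1cc(C(=O)OCc2ccccc2)c(-c2c(C(=O)OCc3ccccc3)cc(OC)c(OC)c2OCc2ccccc2)c(OCc2ccccc2)c1OC | intermediate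
7 | [6,6'-bis(benzyloxy)-4,4',5,5'-tetramethoxybiphenyl-2,2'-diyl]dimethanol | COc1cc(CO)c(-c2c(CO)cc(OC)c(OC)c2OCc2ccccc2)c(OCc2ccccc2)c1OC | intermediate
8 | 6,6'-bis(benzyloxy)-4,4',5,5'-tetramethoxybiphenyl-2,2'-dicarbaldehyde | COc1cc(C=O)c(-c2c(C=O)cc(OC)c(OC)c2OCc2ccccc2)c(OCc2ccccc2)c1OC | intermediate
9 | 3-chloroperoxybenzoic acid | O=C(OO)c1cccc(Cl)c1 | starting material
10 | 6,6'-bis(benzyloxy)-4,4',5,5'-tetramethoxybiphenyl-2,2'-diyl diformate | COc1cc(OC=O)c(-c2c(OC=O)cc(OC)c(OC)c2OCc2ccccc2)c(OCc2ccccc2)c1OC | intermediate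
11 | 6,6'-bis(benzyloxy)-4,4',5,5'-tetramethoxybiphenyl-2,2'-diol | COc1cc(O)c(-c2c(O)cc(OC)c(OC)c2OCc2ccccc2)c(OCc2ccccc2)c1OC | intermediate
12 | chloromethyl methyl ether | COCCl | starting material
13 | 6,6'-bis(benzyloxy)-4,4',5,5'-tetramethoxy-2,2'-bis(methoxymethoxy)biphenyl | COCOc1cc(OC)c(OC)c(OCc2ccccc2)c1-c1c(OCOC)cc(OC)c(OC)c1OCc1ccccc1 | intermediate
14 | ethyl diethoxyacetate | CCOC(=O)C(OCC)OCC | starting material
15 | 3,3'-dilithio derivative of 13 | COCOc1c([Li])c(OC)c(OC)c(OCc2ccccc2)c1-c1c(OCOC)c([Li])c(OC)c(OC)c1OCc1ccccc1 | intermediate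
16 | 1,1'-[6,6'-bis(benzyloxy)-4,4',5,5'-tetramethoxy-2,2'-bis(methoxymethoxy)biphenyl-3,3'-diyl]bis(2,2-diethoxyethan-1-one) | CCOC(OCC)C(=O)c1c(OC)c(OC)c(OCc2ccccc2)c(-c2c(OCc3ccccc3)c(OC)c(OC)c(C(=O)C(OCC)OCC)c2OCOC)c1OCOC | intermediate
17 | benzyl alcohol | OCc1ccccc1 | starting material
18 | 6,6'-bis(benzyloxy)-2,2'-diethoxy-4,4',5,5'-tetramethoxy-7,7'-bibenzofuran-3,3'(2H,2'H)-dione (C2 epimers) | CCOC1Oc2c(-c3c(OCc4ccccc4)c(OC)c(OC)c4c3OC(OCC)C4=O)c(OCc3ccccc3)c(OC)c(OC)c2C1=O | intermediate
19 | 2,2',6,6'-tetrakis(benzyloxy)-4,4',5,5'-tetramethoxy-7,7'-bibenzofuran-3,3'(2H,2'H)-dione (C2 epimers) | COc1c(OCc2ccccc2)c(-c2c(OCc3ccccc3)c(OC)c(OC)c3c2OC(OCc2ccccc2)C3=O)c2c(c1OC)C(=O)C(OCc1ccccc1)O2 | intermediate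
20 | dicesium 2,2',6,6'-tetrakis(benzyloxy)-4,4',5,5'-tetramethoxy-7,7'-bibenzofuran-3,3'-bis(olate) | COc1c(OC)c2c([O-])c(OCc3ccccc3)oc2c(-c2c(OCc3ccccc3)c(OC)c(OC)c3c([O-])c(OCc4ccccc4)oc23)c1OCc1ccccc1.[Cs+].[Cs+] | intermediate
21 | (2R,2'R)-2,2',6,6'-tetrakis(benzyloxy)-4,4',5,5'-tetramethoxy-2,2'-dimethyl-7,7'-bibenzofuran-3,3'(2H,2'H)-dione | COc1c(OCc2ccccc2)c(-c2c(OCc3ccccc3)c(OC)c(OC)c3c2O[C@@](C)(OCc2ccccc2)C3=O)c2c(c1OC)C(=O)[C@](C)(OCc1ccccc1)O2 | intermediate
22 | (2R,2'R)-2,2',6,6'-tetrahydroxy-4,4',5,5'-tetramethoxy-2,2'-dimethyl-7,7'-bibenzofuran-3,3'(2H,2'H)-dione | COc1c(O)c(-c2c(O)c(OC)c(OC)c3c2O[C@@](C)(O)C3=O)c2c(c1OC)C(=O)[C@](C)(O)O2 | target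

**Step count**

Total steps: 10. Longest linear sequence: 10 (from ellagic acid).

**Steps most likely to fail**

1. Step 9. The ion pair may discriminate the two faces of the planar olate too weakly at one or both sites, or some methylation may leak to the C3 oxygen. Fallback: from 19, methylate without asymmetric induction (MeI, K2CO3, Bu4NBr, toluene) to the stereoisomer mixture of the tetrabenzyl dimethyl bis-ketal F1. The (2R*,2'S*) diastereomer is removed on silica and the (2R*,2'R*) racemate is resolved by preparative chromatography on a chiral stationary phase (cellulose tris(3,5-dimethylphenylcarbamate)). The ketal cannot epimerise, so the separated enantiomer is stable, and the route is rejoined at 21.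

2. Step 8. Ionisation of an acetal carbon next to a ketone is slow, so exchange may stall at the ethoxy stage, and prolonged heating with acid may begin to strip the aryl benzyl ethers. Fallback: from 16, hydrolyse with aqueous CF3CO2H in CH2Cl2 to the bis(2-hydroxybenzofuran-3-one) F2 (the glyoxal hemiacetal). This is converted with SOCl2 and catalytic DMF into the bis(2-chlorobenzofuran-3-one) F3, and the chloride is displaced with BnOH and Ag2CO3 in CH2Cl2 in a Koenigs–Knorr-type substitution. The route is rejoined at 19.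

3. Step 7. Deprotonation at the benzylic CH2 of the aryl benzyl ethers (followed by Wittig rearrangement) may compete with the double ring lithiation, or the second lithiation may stay incomplete. Fallback: from 13, brominate the single free position of each core ring with NBS in MeCN to the 3,3'-dibromide F4. Bromine–lithium exchange with n-BuLi in THF at -78 °C, which outruns any deprotonation, gives the same dilithio species 15, and acylation with 14 as in step 7 rejoins the route at 16.

**Further compounds**

F1 | step 9 | 2,2',6,6'-tetrakis(benzyloxy)-4,4',5,5'-tetramethoxy-2,2'-dimethyl-7,7'-bibenzofuran-3,3'(2H,2'H)-dione, mixture of C2/C2' stereoisomers | COc1c(OCc2ccccc2)c(-c2c(OCc3ccccc3)c(OC)c(OC)c3c2OC(C)(OCc2ccccc2)C3=O)c2c(c1OC)C(=O)C(C)(OCc1ccccc1)O2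
F2 | step 8 | 6,6'-bis(benzyloxy)-2,2'-dihydroxy-4,4',5,5'-tetramethoxy-7,7'-bibenzofuran-3,3'(2H,2'H)-dione (C2 epimers) | COc1c(OCc2ccccc2)c(-c2c(OCc3ccccc3)c(OC)c(OC)c3c2OC(O)C3=O)c2c(c1OC)C(=O)C(O)O2
F3 | step 8 | 6,6'-bis(benzyloxy)-2,2'-dichloro-4,4',5,5'-tetramethoxy-7,7'-bibenzofuran-3,3'(2H,2'H)-dione (C2 epimers) | COc1c(OCc2ccccc2)c(-c2c(OCc3ccccc3)c(OC)c(OC)c3c2OC(Cl)C3=O)c2c(c1OC)C(=O)C(Cl)O2
F4 | step 7 | 6,6'-bis(benzyloxy)-3,3'-dibromo-4,4',5,5'-tetramethoxy-2,2'-bis(methoxymethoxy)biphenyl | COCOc1c(Br)c(OC)c(OC)c(OCc2ccccc2)c1-c1c(OCOC)c(Br)c(OC)c(OC)c1OCc1ccccc1
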